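**Retrosynthetic overview**

1. Caraganin B is a 5-hydroxy-7-methoxyisoflavone whose ring B (2′,4′-dihydroxyphenyl) carries at C5′ an (R)-1-(4-hydroxyphenyl)-3-(2,4-dimethoxyphenyl)allyl group. Rings A and B and both pendant aryl rings are bought intact; ring C (the pyran-4-one) is the only ring made, and it is made last, in the key step.
2. Key disconnection C3–C1′. The enabling feature is the free 2′-OH of ring B ortho to C1′, together with C3 being the α-carbon of the C4 ketone next to the C2–H carbon. Tying O2′ to a nitrogen on C2 gives the array C1′=C2′–O2′–N–C2=C3; its [3,3] shift (N–O cleaved) makes C3–C1′ and returns the 2′-OH, and a ring-A phenol then closes ring C with loss of NH3.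
3. Partners for that step: an o-hydroxyaryl enaminone (one step from the ring-A acetophenone) and an O-aryl acetohydroximate, in which O2′ is put on an aryl bromide by Pd-catalysed C–O coupling.
4. The single stereocentre comes from a Rh/chiral-diene 1,4-addition of an arylboronic acid to a chalcone (Claisen–Schmidt product); the E-styrene from ketone reduction and dehydration.
5. End game: fluoride cleavage of two aryl TBS ethers.

Key step: step 8

Assumption: the stereocentre of the target is (R) as drawn; the (S,S)-diene in step 4 is assigned by analogy with the usual facial sense for β-aryl (E)-enones (aryl to the Si face of C-β), and the (R,R)-ligand is used instead if the first run shows the opposite sense.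

**Route**

Step 1
Reactants: 1 1-(2,6-dihydroxy-4-methoxyphenyl)ethan-1-one
Product: 2 ring-A enaminone
Conditions: t-BuOCH(NMe2)2 (2 equiv), toluene, 90 °C
Reagents that add atoms: tert-butoxybis(dimethylamino)methane (Bredereck's reagent), CC(C)(C)OC(N(C)C)N(C)C
Why: Aminomethylenation of the aryl methyl ketone by a formamide aminal ester (enaminone synthesis) should occur at the only enolisable position and give the E-enaminone, and this tert-butoxy reagent cannot O-methylate the two phenols as DMF dimethyl acetal might.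

Step 2
Reactants: 3 4-bromo-2-hydroxybenzaldehyde; 4 1-(2,4-dimethoxyphenyl)ethan-1-one
Product: 5 2-hydroxychalcone
Conditions: KOH (50 % aq., 3 equiv), EtOH, 0 °C → rt; AcOH to pH 6 at 0 °C
Reagents that add atoms: none
Why: Claisen–Schmidt condensation of the only enolisable ketone with the non-enolisable aldehyde should give the thermodynamic E-enone, and the basic medium keeps the product as its phenoxide so that it cannot close to a flavylium salt.

Step 3
Reactants: 5 2-hydroxychalcone
Product: 6 O-TBS chalcone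
Conditions: TBSCl (1.2 equiv), imidazole (2.5 equiv), DMF, rt
Reagents that add atoms: tert-butyldimethylsilyl chloride, CC(C)(C)[Si](C)(C)Cl
Why: Standard phenol silylation; the silyl ether prevents hemiketal/4H-chromene formation after the conjugate addition and later attack of O4′ on the styrene, and it is removable at the end without acid.

Step 4
Reactants: 6 O-TBS chalcone; 7 [4-(tert-butyldimethylsilyloxy)phenyl]boronic acid (2 equiv)
Product: 8 (R)-β,β-diaryl ketone
Conditions: [RhCl(C2H4)2]2 (2.5 mol %), (S,S)-Ph-bod* [(1S,4S)-2,5-diphenylbicyclo[2.2.2]octa-2,5-diene] (5.5 mol %), KOH (10 mol %), dioxane/H2O 10:1, 40 °C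
Reagents that add atoms: none
Why: Rh(I)-catalysed asymmetric 1,4-addition of an arylboronic acid to an enone (Hayashi–Miyaura reaction), with close precedent on chalcones: the aryl–Rh/chiral diene complex should carbometalate the Si face of C-β, so the (R) stereocentre is set by catalyst control, while the aryl bromide and the silyl ethers are inert under these near-neutral conditions.

Step 5
Reactants: 8 (R)-β,β-diaryl ketone
Product: 9 benzylic alcohol (both carbinol epimers)
Conditions: NaBH4, THF/EtOH 4:1, 0 °C → rt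
Reagents that add atoms: none
Why: Borohydride reduction of the aryl ketone; the carbinol configuration is irrelevant because this carbon becomes sp2 in step 6.

Step 6
Reactants: 9 benzylic alcohol
Product: 10 (R,E)-aryl bromide
Conditions: PPTS (10 mol %), toluene, 4 Å MS, 80 °C
Reagents that add atoms: none
Why: Acid-catalysed E1 dehydration through the 2,4-dimethoxybenzylic cation should give only the conjugated styrene (β-hydrogens exist only on C2) as the thermodynamic E isomer, and C1 never carries charge, so its configuration is kept.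

Step 7
Reactants: 10 (R,E)-aryl bromide; 11 ethyl N-hydroxyethanimidate (ethyl acetohydroximate)
Product: 12 O-aryl acetohydroximate
Conditions: [(allyl)PdCl]2 (1 mol %), t-BuBrettPhos (3 mol %), Cs2CO3 (1.5 equiv), toluene, 65 °C
Reagents that add atoms: none
Why: Pd-catalysed C–O cross-coupling (Buchwald–Hartwig type) of an unhindered aryl bromide with ethyl acetohydroximate as a hydroxylamine equivalent has close precedent, and Cs2CO3 in toluene should not touch the aryl silyl ethers or the doubly benzylic C–H.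

Step 8
Reactants: 12 O-aryl acetohydroximate; 2 ring-A enaminone (1.5 equiv)
Product: 16 bis-TBS isoflavone, via aryloxyamine 13 (not isolated), via N-aryloxy enaminone 14 (not isolated), via rearranged aminoenone 15 (not isolated)
Conditions: p-TsOH·H2O (1.1 equiv), THF/H2O 20:1, 0 °C → rt; then 2, EtOH/AcOH 5:1, rt → 70 °C
Reagents that add atoms: none
Why: Proposed new method: acid hydrolysis of the hydroximate frees aryloxyamine 13, whose NH2 exchanges with the NMe2 group of 2 by addition–elimination at C-β to give 14, a 3-aza-4-oxa-1,5-diene (C1′=C2′–O–N–C2=C3) that should undergo a charge-accelerated [3,3]-sigmatropic shift with cleavage of the weak N–O bond, forming C3–C1′ and, after tautomerisation of the dienone, the 2′-phenol of aminoenone 15. The closest known reaction type is the acid-mediated [3,3] rearrangement of O-aryl oxime ethers (N-aryloxy enamines), including those of 1,3-dicarbonyl compounds, used to make benzofurans (the oxygen analogue of the Fischer indole synthesis), combined here with the standard chromone annulation of o-hydroxyaryl enaminones. Ring C closes by 6-endo-trig oxa-Michael addition of either (equivalent) ring-A ortho-phenol to C2 followed by β-elimination of ammonia; the competing 5-exo closure by the new 2′-OH would give a 3-(2-hydroxyaroyl)benzofuran, an isomer of 16 that is expected, by analogy with the known conversion of 3-(2-hydroxybenzoyl)benzofurans into 2′-hydroxyisoflavones, to reopen and reclose to 16, so both channels should drain to the same product. No stereocentre is formed, and the remote allylic stereocentre is untouched because the medium is a buffered weak acid free of strong base. The step needs regioselectivity for C1′ over C3′ (the two carbons ortho to O2′), secured because C1′ is para to the donor O4′ and unhindered whereas C3′ is flanked by the bulky OTBS group; it also needs exchange at C-β instead of at the hindered, hydrogen-bonded C4 carbonyl, and [3,3] shift before loss of the aryloxyamine, for which excess 2 and the staged temperature are chosen (5-hydroxy-7-methoxychromone formed early can re-enter by conjugate addition/ring opening with 13).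

Step 9
Reactants: 16 bis-TBS isoflavone
Product: 17 caraganin B
Conditions: TBAF (2.5 equiv), AcOH (2.5 equiv), THF, 0 °C
Reagents that add atoms: none
Why: Fluoride cleavage of the two aryl silyl ethers, buffered with acetic acid so that neither acid (cyclisation of O4′ onto the styrene) nor strong base (alkene migration into conjugation with the diarylmethine) is present.

**Compound list**

1 | 1-(2,6-dihydroxy-4-methoxyphenyl)ethan-1-one | CC(=O)c1c(O)cc(OC)cc1O | starting material
2 | (E)-3-(dimethylamino)-1-(2,6-dihydroxy-4-methoxyphenyl)prop-2-en-1-one | CN(C)/C=C/C(=O)c1c(O)cc(OC)cc1O | intermediate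
3 | 4-bromo-2-hydroxybenzaldehyde | O=Cc1ccc(Br)cc1O | starting material
4 | 1-(2,4-dimethoxyphenyl)ethan-1-one | CC(=O)c1ccc(OC)cc1OC | starting material
5 | (E)-3-(4-bromo-2-hydroxyphenyl)-1-(2,4-dimethoxyphenyl)prop-2-en-1-one | COc1ccc(C(=O)/C=C/c2ccc(Br)cc2O)c(OC)c1 | intermediate
6 | (E)-3-[4-bromo-2-(tert-butyldimethylsilyloxy)phenyl]-1-(2,4-dimethoxyphenyl)prop-2-en-1-one | COc1ccc(C(=O)/C=C/c2ccc(Br)cc2O[Si](C)(C)C(C)(C)C)c(OC)c1 | intermediate
7 | [4-(tert-butyldimethylsilyloxy)phenyl]boronic acid | CC(C)(C)[Si](C)(C)Oc1ccc(B(O)O)cc1 | starting material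
8 | (3R)-3-[4-bromo-2-(tert-butyldimethylsilyloxy)phenyl]-3-[4-(tert-butyldimethylsilyloxy)phenyl]-1-(2,4-dimethoxyphenyl)propan-1-one | COc1ccc(C(=O)C[C@H](c2ccc(O[Si](C)(C)C(C)(C)C)cc2)c2ccc(Br)cc2O[Si](C)(C)C(C)(C)C)c(OC)c1 | intermediate
9 | (3R)-3-[4-bromo-2-(tert-butyldimethylsilyloxy)phenyl]-3-[4-(tert-butyldimethylsilyloxy)phenyl]-1-(2,4-dimethoxyphenyl)propan-1-ol, mixture of C1 epimers | COc1ccc(C(O)C[C@H](c2ccc(O[Si](C)(C)C(C)(C)C)cc2)c2ccc(Br)cc2O[Si](C)(C)C(C)(C)C)c(OC)c1 | intermediate
10 | 4-bromo-2-(tert-butyldimethylsilyloxy)-1-[(1R,2E)-3-(2,4-dimethoxyphenyl)-1-[4-(tert-butyldimethylsilyloxy)phenyl]prop-2-en-1-yl]benzene | COc1ccc(/C=C/[C@H](c2ccc(O[Si](C)(C)C(C)(C)C)cc2)c2ccc(Br)cc2O[Si](C)(C)C(C)(C)C)c(OC)c1 | intermediate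
11 | ethyl N-hydroxyethanimidate (ethyl acetohydroximate) | CCOC(C)=NO | starting material
12 | ethyl N-{3-(tert-butyldimethylsilyloxy)-4-[(1R,2E)-3-(2,4-dimethoxyphenyl)-1-[4-(tert-butyldimethylsilyloxy)phenyl]prop-2-en-1-yl]phenoxy}ethanimidate | COc1ccc(/C=C/[C@H](c2ccc(O[Si](C)(C)C(C)(C)C)cc2)c2ccc(ON=C(C)OCC)cc2O[Si](C)(C)C(C)(C)C)c(OC)c1 | intermediate
13 | O-{3-(tert-butyldimethylsilyloxy)-4-[(1R,2E)-3-(2,4-dimethoxyphenyl)-1-[4-(tert-butyldimethylsilyloxy)phenyl]prop-2-en-1-yl]phenyl}hydroxylamine (formed in the flask, step 8) | COc1ccc(/C=C/[C@H](c2ccc(O[Si](C)(C)C(C)(C)C)cc2)c2ccc(ON)cc2O[Si](C)(C)C(C)(C)C)c(OC)c1 | intermediate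
14 | (Z)-3-({3-(tert-butyldimethylsilyloxy)-4-[(1R,2E)-3-(2,4-dimethoxyphenyl)-1-[4-(tert-butyldimethylsilyloxy)phenyl]prop-2-en-1-yl]phenoxy}amino)-1-(2,6-dihydroxy-4-methoxyphenyl)prop-2-en-1-one (formed in the flask, step 8) | COc1ccc(/C=C/[C@H](c2ccc(O[Si](C)(C)C(C)(C)C)cc2)c2ccc(ON/C=C\C(=O)c3c(O)cc(OC)cc3O)cc2O[Si](C)(C)C(C)(C)C)c(OC)c1 | intermediate
15 | 3-amino-1-(2,6-dihydroxy-4-methoxyphenyl)-2-{2-hydroxy-4-(tert-butyldimethylsilyloxy)-5-[(1R,2E)-3-(2,4-dimethoxyphenyl)-1-[4-(tert-butyldimethylsilyloxy)phenyl]prop-2-en-1-yl]phenyl}prop-2-en-1-one (formed in the flask, step 8) | COc1ccc(/C=C/[C@H](c2ccc(O[Si](C)(C)C(C)(C)C)cc2)c2cc(C(=CN)C(=O)c3c(O)cc(OC)cc3O)c(O)cc2O[Si](C)(C)C(C)(C)C)c(OC)c1 | intermediate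
16 | 5-hydroxy-3-{2-hydroxy-4-(tert-butyldimethylsilyloxy)-5-[(1R,2E)-3-(2,4-dimethoxyphenyl)-1-[4-(tert-butyldimethylsilyloxy)phenyl]prop-2-en-1-yl]phenyl}-7-methoxy-4H-chromen-4-one | COc1ccc(/C=C/[C@H](c2ccc(O[Si](C)(C)C(C)(C)C)cc2)c2cc(-c3coc4cc(OC)cc(O)c4c3=O)c(O)cc2O[Si](C)(C)C(C)(C)C)c(OC)c1 | intermediate
17 | caraganin B, 3-{5-[(1R,2E)-3-(2,4-dimethoxyphenyl)-1-(4-hydroxyphenyl)prop-2-en-1-yl]-2,4-dihydroxyphenyl}-5-hydroxy-7-methoxy-4H-chromen-4-one | COc1ccc(/C=C/[C@H](c2ccc(O)cc2)c2cc(-c3coc4cc(OC)cc(O)c4c3=O)c(O)cc2O)c(OC)c1 | target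

**Step count and risks**

Total step count: 9. Longest linear sequence: 8 steps (steps 2–9, from 3 and 4); the enaminone branch is one step.

Steps most likely to fail:

Step 8 (proposed new method). The exchanged enaminone may close ring C before the [3,3] shift and expel the aryloxyamine; the aldoxime tautomer may eliminate the phenol (nitrile formation); or the acid may hydrate or oligomerise the electron-rich styrene. The fallback uses known Suzuki–Miyaura chemistry, sets out from 12 and returns at 16. Reductive N–O cleavage of 12 (Zn, AcOH/THF, rt) should give the phenol F1. Iodination of its phenoxide (I2, morpholine, CH2Cl2, 0 °C) at the only unhindered ortho position should give the 2-iodophenol F2. Miyaura borylation (B2pin2, PdCl2(dppf), KOAc, dioxane, 80 °C) should give the pinacol boronate F3. Separately, iodocyclisation of enaminone 2 (I2, CHCl3, rt) should give the 3-iodochromone F4. Suzuki–Miyaura coupling of F3 with F4 (Pd(PPh3)4, Na2CO3, DME/H2O, 80 °C) should then give 16, which goes on to step 9.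

Step 4. Carbometalation next to the ortho-silyloxy group may be slow, with protodeboronation taking over, or facial discrimination on the acyclic enone may be poor because the two aryl groups at the new centre are alike in size. The fallback moves the addition to a rigid cyclic enoate; it sets out from 3 and returns at 8. Wittig olefination/lactonisation of 3 (Ph3P=CHCO2Et, PhNEt2, reflux) should give 7-bromocoumarin F5. Rh/(R)-SEGPHOS-catalysed addition of 7 (Rh(acac)(C2H4)2, dioxane/H2O, 60 °C), a substrate class with close precedent for high enantioselectivity, should give the dihydrocoumarin F6. Aminolysis (MeNHOMe·HCl, AlMe3, CH2Cl2) should give the phenolic Weinreb amide F7, and silylation (TBSCl, imidazole) the silyl ether F8. Addition of commercial 2,4-dimethoxyphenylmagnesium bromide (THF, 0 °C) should give 8.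

Step 7. Hydrodebromination or slow C–O reductive elimination may outrun the coupling, or the base may start to cleave the silyl ethers. The fallback replaces the Pd step by a Cu-mediated O-arylation; it sets out from 10 and returns at 13. Bromine–lithium exchange and borylation (n-BuLi, THF, −78 °C; B(OiPr)3; aq. NH4Cl) should give the boronic acid F9. Chan–Lam coupling with N-hydroxyphthalimide (Cu(OAc)2, pyridine, 4 Å MS, DCE, air, rt) should give the N-aryloxyphthalimide F10. Hydrazinolysis (N2H4·H2O, CH2Cl2/MeOH, rt) should give aryloxyamine 13, which enters step 8 at the exchange stage.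

**Further compounds**

F1 | step 8 | 3-(tert-butyldimethylsilyloxy)-4-[(1R,2E)-3-(2,4-dimethoxyphenyl)-1-[4-(tert-butyldimethylsilyloxy)phenyl]prop-2-en-1-yl]phenol | COc1ccc(/C=C/[C@H](c2ccc(O[Si](C)(C)C(C)(C)C)cc2)c2ccc(O)cc2O[Si](C)(C)C(C)(C)C)c(OC)c1
F2 | step 8 | 5-(tert-butyldimethylsilyloxy)-4-[(1R,2E)-3-(2,4-dimethoxyphenyl)-1-[4-(tert-butyldimethylsilyloxy)phenyl]prop-2-en-1-yl]-2-iodophenol | COc1ccc(/C=C/[C@H](c2ccc(O[Si](C)(C)C(C)(C)C)cc2)c2cc(I)c(O)cc2O[Si](C)(C)C(C)(C)C)c(OC)c1
F3 | step 8 | 5-(tert-butyldimethylsilyloxy)-4-[(1R,2E)-3-(2,4-dimethoxyphenyl)-1-[4-(tert-butyldimethylsilyloxy)phenyl]prop-2-en-1-yl]-2-(4,4,5,5-tetramethyl-1,3,2-dioxaborolan-2-yl)phenol | COc1ccc(/C=C/[C@H](c2ccc(O[Si](C)(C)C(C)(C)C)cc2)c2cc(B3OC(C)(C)C(C)(C)O3)c(O)cc2O[Si](C)(C)C(C)(C)C)c(OC)c1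
F4 | step 8 | 5-hydroxy-3-iodo-7-methoxy-4H-chromen-4-one | COc1cc(O)c2c(=O)c(I)coc2c1
F5 | step 4 | 7-bromo-2H-chromen-2-one (7-bromocoumarin) | O=c1ccc2ccc(Br)cc2o1
F6 | step 4 | (4R)-7-bromo-4-[4-(tert-butyldimethylsilyloxy)phenyl]chroman-2-one | O=C1C[C@H](c2ccc(O[Si](C)(C)C(C)(C)C)cc2)c2ccc(Br)cc2O1
F7 | step 4 | (3R)-3-(4-bromo-2-hydroxyphenyl)-3-[4-(tert-butyldimethylsilyloxy)phenyl]-N-methoxy-N-methylpropanamide | CON(C)C(=O)C[C@H](c1ccc(O[Si](C)(C)C(C)(C)C)cc1)c1ccc(Br)cc1O
F8 | step 4 | (3R)-3-[4-bromo-2-(tert-butyldimethylsilyloxy)phenyl]-3-[4-(tert-butyldimethylsilyloxy)phenyl]-N-methoxy-N-methylpropanamide | CON(C)C(=O)C[C@H](c1ccc(O[Si](C)(C)C(C)(C)C)cc1)c1ccc(Br)cc1O[Si](C)(C)C(C)(C)C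
F9 | step 7 | {3-(tert-butyldimethylsilyloxy)-4-[(1R,2E)-3-(2,4-dimethoxyphenyl)-1-[4-(tert-butyldimethylsilyloxy)phenyl]prop-2-en-1-yl]phenyl}boronic acid | COc1ccc(/C=C/[C@H](c2ccc(O[Si](C)(C)C(C)(C)C)cc2)c2ccc(B(O)O)cc2O[Si](C)(C)C(C)(C)C)c(OC)c1
F10 | step 7 | 2-{3-(tert-butyldimethylsilyloxy)-4-[(1R,2E)-3-(2,4-dimethoxyphenyl)-1-[4-(tert-butyldimethylsilyloxy)phenyl]prop-2-en-1-yl]phenoxy}isoindoline-1,3-dione | COc1ccc(/C=C/[C@H](c2ccc(O[Si](C)(C)C(C)(C)C)cc2)c2ccc(ON3C(=O)c4ccccc4C3=O)cc2O[Si](C)(C)C(C)(C)C)c(OC)c1
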